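**Retrosynthetic overview**

1. The target is fisetinidol-(4β→6)-fisetinidol-4β-ol (upper unit rings A/C/B, lower unit rings D/F/E). The last operations are hydrogenolysis of seven benzyl ethers and equatorial hydride delivery to the C4′ ketone of a ring F 3-hydroxyflavanone.
2. Ring F is cut at O1′–C2′ to a (2R,3S)-chalcone epoxide. The chalcone comes from an acetyl group placed on ring D at an aryl bromide (Stille) and 3,4-bis(benzyloxy)benzaldehyde.
3. Feature: in ring C, C4 carries the ring D aryl group and lies ortho to O1 on ring A. O1–C8a–C4a–C4 is therefore an o-quinone methide and C2–C3 a two-carbon enol partner, and C3–C4 and O1–C2 are cut together.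
4. Forward, a chiral phosphoric acid joins a racemic o-hydroxybenzhydrol and a (Z)-α-benzyloxy enol silane to the 3,4-cis 2-hydroxyflavan hemiketal (C3 and C4 set). Hydride addition to the derived oxocarbenium ion would enter anti to O3 and give the 2,3-cis series, so C2 is set instead by reduction of the ketone tautomer and SN1 reclosure of O1–C2 anti to O3.
5. Ring order: C (step 6, C2 fixed in step 8), then F (step 14).

Key step: step 6

Remark (notation): flavan numbering is used; Bn = benzyl; U = (2R,3S,4R)-3,7-bis(benzyloxy)-2-[3,4-bis(benzyloxy)phenyl]chroman-4-yl, the 2,3-trans-3,4-cis upper unit (C4 is R while ring D carries benzyl ethers and S in the free target, by a change of CIP priority only).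
Remark (assumption): the sense of induction of the phosphoric acid with this nucleophile cannot be predicted; the (R)-catalyst is written, and its enantiomer would be used if C4 formed with the opposite configuration.

**Route**

Step 1
Reactants: 1 2,4-dihydroxybenzaldehyde
Product: 2 4-(benzyloxy)-2-hydroxybenzaldehyde
Conditions: BnBr, NaHCO3, KI (cat.), MeCN, 80 °C
Reagents that add atoms: benzyl bromide, BrCc1ccccc1
Why: Williamson etherification under weak base, selective for the 4-OH because the 2-OH is hydrogen-bonded to the aldehyde and less nucleophilic.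

Step 2
Reactants: 3 4,6-dibromoresorcinol
Product: 4 1,5-bis(benzyloxy)-2,4-dibromobenzene
Conditions: BnBr, K2CO3, DMF, 60 °C
Reagents that add atoms: benzyl bromide, BrCc1ccccc1
Why: Double Williamson etherification of a symmetrical resorcinol, with no selectivity question.

Step 3
Reactants: 2 4-(benzyloxy)-2-hydroxybenzaldehyde; 4 1,5-bis(benzyloxy)-2,4-dibromobenzene
Product: 7 rac-[4-(benzyloxy)-2-hydroxyphenyl][2,4-bis(benzyloxy)-5-bromophenyl]methanol, via sodium phenoxide 5 (not isolated), via aryllithium 6 (not isolated)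
Conditions: 2, NaH, THF, 0 °C; 4, n-BuLi, THF, −78 °C; combine, −78 → −20 °C; pH 7 buffer; Et3N-deactivated silica
Reagents that add atoms: none
Why: Bromine–lithium exchange on one of two equivalent bromides and 1,2-addition of the aryllithium to the aldehyde, whose phenol is held as its sodium salt so that no organolithium is consumed; the carbinol centre is racemic and is erased in step 6.

Step 4
Reactants: 8 1,2-bis(benzyloxy)-4-bromobenzene; 9 2-(benzyloxy)-N-methoxy-N-methylacetamide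
Product: 11 2-(benzyloxy)-1-[3,4-bis(benzyloxy)phenyl]ethan-1-one, via aryllithium 10 (not isolated)
Conditions: n-BuLi, THF, −78 °C; then 9, −78 → 0 °C; 1 M HCl
Reagents that add atoms: none
Why: Weinreb ketone synthesis, in which the chelated tetrahedral intermediate prevents a second addition.

Step 5
Reactants: 11 2-(benzyloxy)-1-[3,4-bis(benzyloxy)phenyl]ethan-1-one
Product: 13 (Z)-{[2-(benzyloxy)-1-[3,4-bis(benzyloxy)phenyl]ethenyl]oxy}trimethylsilane, via lithium enolate 12 (not isolated)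
Conditions: LiN(SiMe3)2, THF, −78 °C; TMSCl, −78 → 0 °C; pentane, filtration, used crude
Reagents that add atoms: chlorotrimethylsilane, C[Si](C)(C)Cl
Why: Kinetic enolisation gives the lithium-chelated (Z)-enolate (enolate O and benzyloxy O cis, aryl cis to H so that allylic strain is avoided), which is silylated on oxygen with retention of geometry.

Step 6
Reactants: 7 rac-[4-(benzyloxy)-2-hydroxyphenyl][2,4-bis(benzyloxy)-5-bromophenyl]methanol; 13 (Z)-enol silane
Product: 16 (3S,4R)-3,7-bis(benzyloxy)-2-[3,4-bis(benzyloxy)phenyl]-4-[2,4-bis(benzyloxy)-5-bromophenyl]chroman-2-ol (3,4-cis, C2 anomers), via o-quinone methide 14 (not isolated), via silyl ketal 15 (not isolated)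
Conditions: (R)-3,3′-bis(2,4,6-triisopropylphenyl)-1,1′-binaphthyl-2,2′-diyl hydrogen phosphate (10 mol%), 13 (1.8 equiv), toluene, −30 °C; then aq. citric acid, 0 °C
Reagents that add atoms: none
Why: Proposed new method: the phosphoric acid protonates the benzhydrol and, after loss of water, holds the (E)-o-quinone methide 14 as a hydrogen-bonded ion pair whose C4 is activated by rings A and D; the enol silane adds through its benzyloxy-bearing carbon (C3) in a Mukaiyama–Michael step and O1 closes on the silyloxycarbenium carbon C2 in a 6-exo-trig ketalisation, overall an asynchronous inverse-demand oxa-Diels–Alder reaction, and the water released in the first stage hydrolyses silyl ketal 15. The closest known reaction type is the chiral phosphoric acid-catalysed formal [4+2] annulation of o-quinone methides from o-hydroxybenzhydrols with enol ethers, enamides and silyl ketene acetals; an α-alkoxy silyl enol ether has not been used in it. C4 is controlled by the catalyst, whose 3,3′-aryl groups shield one face of the bound quinone methide, and the racemic carbinol of 7 is irrelevant because it is erased on ionisation. C3 is set relative to C4 by endo approach of the (Z)-alkene, with OSiMe3 and OBn under the heterodiene and the ring D aryl group outside, which gives the 3,4-cis adduct. The step needs regio-, enantio- and diastereoselectivity: the aryl- and silyloxy-stabilised cation at C2 decides which alkene carbon bonds to C4, the free ortho phenol gives two-point binding to the phosphate, and the single (Z) geometry of 13 and (E) geometry of 14 translate into one relative configuration.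

Step 7
Reactants: 16 hemiketal
Product: 18 (1RS,2S,3R)-2-(benzyloxy)-1-[3,4-bis(benzyloxy)phenyl]-3-[4-(benzyloxy)-2-hydroxyphenyl]-3-[2,4-bis(benzyloxy)-5-bromophenyl]propan-1-ol, via open-chain ketone 17 (not isolated)
Conditions: NaBH4, THF/MeOH, −20 → 0 °C
Reagents that add atoms: none
Why: Borohydride reduction of the aryl ketone reached by ring–chain tautomerism of the hemiketal; the new carbinol centre forms as an epimer mixture (anti expected to predominate by chelation and sterics) and is erased on ionisation in step 8.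

Step 8
Reactants: 18 hydroxy phenol (C1 epimers)
Product: 19 (2R,3S,4R)-3,7-bis(benzyloxy)-2-[3,4-bis(benzyloxy)phenyl]-4-[2,4-bis(benzyloxy)-5-bromophenyl]chroman (2,3-trans-3,4-cis)
Conditions: TsOH·H2O (10 mol%), 4 Å MS, CH2Cl2, 0 °C → rt
Reagents that add atoms: none
Why: Acid-catalysed SN1 cycloetherification (the classical flavan ring closure): the 3,4-bis(benzyloxy)benzyl cation is captured by the ring A phenol through the conformer that keeps C3–H in the plane of the cation (minimal allylic 1,3-strain) with O1 anti to the C3–O bond, which puts the 2-aryl and 3-benzyloxy groups trans and sets C2 (R) from either carbinol epimer.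

Step 9
Reactants: 19 bromo flavan
Product: 21 1-[2,4-bis(benzyloxy)-5-U-phenyl]ethan-1-one, via enol ether 20 (not isolated)
Conditions: tributyl(1-ethoxyvinyl)stannane, Pd(PPh3)4 (5 mol%), toluene, 105 °C; then 1 M HCl, THF, rt
Reagents that add atoms: tributyl(1-ethoxyvinyl)stannane, CCCC[Sn](CCCC)(CCCC)C(=C)OCC; water, O
Why: Stille coupling of the aryl bromide with an acetyl anion equivalent, followed by hydrolysis of the enol ether to the methyl ketone.

Step 10
Reactants: 21 aryl methyl ketone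
Product: 22 1-[4-(benzyloxy)-2-hydroxy-5-U-phenyl]ethan-1-one
Conditions: MgBr2·OEt2 (3 equiv), toluene/Et2O, 70 °C; then 1 M HCl
Reagents that add atoms: none
Why: Chelation-directed Lewis acid debenzylation: magnesium bridges the ketone and the ortho ether oxygen, and bromide removes only that benzyl group, freeing the phenol that will become O1′.

Step 11
Reactants: 22 2-hydroxyacetophenone
Product: 24 1-[4-(benzyloxy)-2-(methoxymethoxy)-5-U-phenyl]ethan-1-one, via sodium phenoxide 23 (not isolated)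
Conditions: NaH (1.05 equiv), DMF, 0 °C; MOMCl, 0 °C → rt
Reagents that add atoms: chloromethyl methyl ether, COCCl
Why: Williamson-type O-alkylation of the chelated phenol as its sodium salt, which masks it so that the aldol condensation and the nucleophilic epoxidation cannot cyclise prematurely.

Step 12
Reactants: 24 MOM-protected acetophenone; 25 3,4-bis(benzyloxy)benzaldehyde
Product: 27 (E)-1-[4-(benzyloxy)-2-(methoxymethoxy)-5-U-phenyl]-3-[3,4-bis(benzyloxy)phenyl]prop-2-en-1-one, via aldol adduct 26 (not isolated)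
Conditions: KOH, EtOH/THF, rt
Reagents that add atoms: none
Why: Claisen–Schmidt condensation, with E1cB dehydration of the aldol giving the (E)-chalcone.

Step 13
Reactants: 27 chalcone
Product: 28 [4-(benzyloxy)-2-(methoxymethoxy)-5-U-phenyl]{(2R,3S)-3-[3,4-bis(benzyloxy)phenyl]oxiran-2-yl}methanone
Conditions: poly-L-leucine, urea–H2O2, DBU, THF, rt
Reagents that add atoms: hydrogen peroxide (as its urea adduct), OO
Why: Juliá–Colonna epoxidation, in which the poly-L-leucine helix directs hydroperoxide addition to one enone face and gives the trans (2R,3S)-epoxide under reagent control, the upper-unit stereocentres being remote.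

Step 14
Reactants: 28 epoxy ketone
Product: 30 (2R,3R)-7-(benzyloxy)-2-[3,4-bis(benzyloxy)phenyl]-3-hydroxy-6-U-chroman-4-one, via phenol epoxide 29 (not isolated)
Conditions: HCl, MeOH/THF, 50 °C
Reagents that add atoms: none
Why: Acid removes the MOM group and the freed phenol opens the epoxide 6-endo at the benzylic carbon with inversion (C2′ R) while C3′ keeps the epoxide C–O bond (R), giving the diequatorial 2,3-trans 3-hydroxyflavanone, which is also the thermodynamic isomer.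

Step 15
Reactants: 30 3-hydroxyflavanone
Product: 31 (2R,3S,4S)-7-(benzyloxy)-2-[3,4-bis(benzyloxy)phenyl]-6-U-chroman-3,4-diol (2,3-trans-3,4-cis)
Conditions: LiBH(s-Bu)3 (2.5 equiv), THF, −78 °C; then H2O
Reagents that add atoms: none
Why: The bulky trialkylborohydride attacks the C4′ carbonyl from the equatorial side, as with 2-substituted cyclohexanones, giving the axial 4′-OH cis to the equatorial 3′-OH (4S); the first equivalent is consumed by the 3′-OH.

Step 16
Reactants: 31 heptabenzyl ether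
Product: 32 (2R,3S,4S)-2-(3,4-dihydroxyphenyl)-6-[(2R,3S,4S)-2-(3,4-dihydroxyphenyl)-3,7-dihydroxychroman-4-yl]chroman-3,4,7-triol
Conditions: H2 (1 atm), Pd(OH)2/C, EtOAc/MeOH, rt; filtration under N2, lyophilisation
Reagents that add atoms: none
Why: Hydrogenolysis of the seven benzyl ethers under neutral conditions, stopped at full debenzylation so that the benzylic C4′–OH, the C2–O1 bonds and the acid- and base-sensitive C4–C6′ link are kept; no stereocentre is touched.

**Compound list**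

1 | 2,4-dihydroxybenzaldehyde | O=Cc1ccc(O)cc1O | starting material
2 | 4-(benzyloxy)-2-hydroxybenzaldehyde | O=Cc1ccc(OCc2ccccc2)cc1O | intermediate
3 | 4,6-dibromoresorcinol | Oc1cc(O)c(Br)cc1Br | starting material
4 | 1,5-bis(benzyloxy)-2,4-dibromobenzene | Brc1cc(Br)c(OCc2ccccc2)cc1OCc1ccccc1 | intermediate
5 | sodium 5-(benzyloxy)-2-formylphenolate | [Na+].[O-]c1cc(OCc2ccccc2)ccc1C=O | intermediate (not isolated)
6 | [2,4-bis(benzyloxy)-5-bromophenyl]lithium | [Li]c1cc(Br)c(OCc2ccccc2)cc1OCc1ccccc1 | intermediate (not isolated)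
7 | rac-[4-(benzyloxy)-2-hydroxyphenyl][2,4-bis(benzyloxy)-5-bromophenyl]methanol | OC(c1ccc(OCc2ccccc2)cc1O)c1cc(Br)c(OCc2ccccc2)cc1OCc1ccccc1 | intermediate
8 | 1,2-bis(benzyloxy)-4-bromobenzene | Brc1ccc(OCc2ccccc2)c(OCc2ccccc2)c1 | starting material
9 | 2-(benzyloxy)-N-methoxy-N-methylacetamide | CON(C)C(=O)COCc1ccccc1 | starting material
10 | [3,4-bis(benzyloxy)phenyl]lithium | [Li]c1ccc(OCc2ccccc2)c(OCc2ccccc2)c1 | intermediate (not isolated)
11 | 2-(benzyloxy)-1-[3,4-bis(benzyloxy)phenyl]ethan-1-one | O=C(COCc1ccccc1)c1ccc(OCc2ccccc2)c(OCc2ccccc2)c1 | intermediate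
12 | lithium (Z)-2-(benzyloxy)-1-[3,4-bis(benzyloxy)phenyl]ethen-1-olate | [Li+].[O-]/C(=C\OCc1ccccc1)c1ccc(OCc2ccccc2)c(OCc2ccccc2)c1 | intermediate (not isolated)
13 | (Z)-{[2-(benzyloxy)-1-[3,4-bis(benzyloxy)phenyl]ethenyl]oxy}trimethylsilane | C[Si](C)(C)O/C(=C\OCc1ccccc1)c1ccc(OCc2ccccc2)c(OCc2ccccc2)c1 | intermediate
14 | (6E)-3-(benzyloxy)-6-{[2,4-bis(benzyloxy)-5-bromophenyl]methylidene}cyclohexa-2,4-dien-1-one | O=C1C=C(OCc2ccccc2)C=C/C1=C\c1cc(Br)c(OCc2ccccc2)cc1OCc1ccccc1 | intermediate (not isolated)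
15 | (3S,4R)-3,7-bis(benzyloxy)-2-[3,4-bis(benzyloxy)phenyl]-4-[2,4-bis(benzyloxy)-5-bromophenyl]-2-(trimethylsilyloxy)chroman | c1ccccc1COc1ccc2c(c1)OC(O[Si](C)(C)C)(c1ccc(OCc3ccccc3)c(OCc3ccccc3)c1)[C@@H](OCc1ccccc1)[C@H]2c1cc(Br)c(OCc3ccccc3)cc1OCc1ccccc1 | intermediate (not isolated)
16 | (3S,4R)-3,7-bis(benzyloxy)-2-[3,4-bis(benzyloxy)phenyl]-4-[2,4-bis(benzyloxy)-5-bromophenyl]chroman-2-ol (C2 anomers) | c1ccccc1COc1ccc2c(c1)OC(O)(c1ccc(OCc3ccccc3)c(OCc3ccccc3)c1)[C@@H](OCc1ccccc1)[C@H]2c1cc(Br)c(OCc3ccccc3)cc1OCc1ccccc1 | intermediate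
17 | (2S,3R)-2-(benzyloxy)-1-[3,4-bis(benzyloxy)phenyl]-3-[4-(benzyloxy)-2-hydroxyphenyl]-3-[2,4-bis(benzyloxy)-5-bromophenyl]propan-1-one | O=C(c1ccc(OCc2ccccc2)c(OCc2ccccc2)c1)[C@@H](OCc1ccccc1)[C@H](c1ccc(OCc2ccccc2)cc1O)c1cc(Br)c(OCc2ccccc2)cc1OCc1ccccc1 | intermediate (not isolated)
18 | (1RS,2S,3R)-2-(benzyloxy)-1-[3,4-bis(benzyloxy)phenyl]-3-[4-(benzyloxy)-2-hydroxyphenyl]-3-[2,4-bis(benzyloxy)-5-bromophenyl]propan-1-ol | OC(c1ccc(OCc2ccccc2)c(OCc2ccccc2)c1)[C@@H](OCc1ccccc1)[C@H](c1ccc(OCc2ccccc2)cc1O)c1cc(Br)c(OCc2ccccc2)cc1OCc1ccccc1 | intermediate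
19 | (2R,3S,4R)-3,7-bis(benzyloxy)-2-[3,4-bis(benzyloxy)phenyl]-4-[2,4-bis(benzyloxy)-5-bromophenyl]chroman | c1ccccc1COc1ccc2c(c1)O[C@H](c1ccc(OCc3ccccc3)c(OCc3ccccc3)c1)[C@@H](OCc1ccccc1)[C@H]2c1cc(Br)c(OCc3ccccc3)cc1OCc1ccccc1 | intermediate
20 | (2R,3S,4R)-3,7-bis(benzyloxy)-2-[3,4-bis(benzyloxy)phenyl]-4-[2,4-bis(benzyloxy)-5-(1-ethoxyvinyl)phenyl]chroman | c1ccccc1COc1ccc2c(c1)O[C@H](c1ccc(OCc3ccccc3)c(OCc3ccccc3)c1)[C@@H](OCc1ccccc1)[C@H]2c1cc(C(=C)OCC)c(OCc3ccccc3)cc1OCc1ccccc1 | intermediate (not isolated)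
21 | 1-[2,4-bis(benzyloxy)-5-U-phenyl]ethan-1-one | c1ccccc1COc1ccc2c(c1)O[C@H](c1ccc(OCc3ccccc3)c(OCc3ccccc3)c1)[C@@H](OCc1ccccc1)[C@H]2c1cc(C(C)=O)c(OCc3ccccc3)cc1OCc1ccccc1 | intermediate
22 | 1-[4-(benzyloxy)-2-hydroxy-5-U-phenyl]ethan-1-one | c1ccccc1COc1ccc2c(c1)O[C@H](c1ccc(OCc3ccccc3)c(OCc3ccccc3)c1)[C@@H](OCc1ccccc1)[C@H]2c1cc(C(C)=O)c(O)cc1OCc1ccccc1 | intermediate
23 | sodium 2-acetyl-5-(benzyloxy)-4-U-phenolate | c1ccccc1COc1ccc2c(c1)O[C@H](c1ccc(OCc3ccccc3)c(OCc3ccccc3)c1)[C@@H](OCc1ccccc1)[C@H]2c1cc(C(C)=O)c([O-])cc1OCc1ccccc1.[Na+] | intermediate (not isolated)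
24 | 1-[4-(benzyloxy)-2-(methoxymethoxy)-5-U-phenyl]ethan-1-one | c1ccccc1COc1ccc2c(c1)O[C@H](c1ccc(OCc3ccccc3)c(OCc3ccccc3)c1)[C@@H](OCc1ccccc1)[C@H]2c1cc(C(C)=O)c(OCOC)cc1OCc1ccccc1 | intermediate
25 | 3,4-bis(benzyloxy)benzaldehyde | O=Cc1ccc(OCc2ccccc2)c(OCc2ccccc2)c1 | starting material
26 | 1-[4-(benzyloxy)-2-(methoxymethoxy)-5-U-phenyl]-3-[3,4-bis(benzyloxy)phenyl]-3-hydroxypropan-1-one (carbinol epimers) | c1ccccc1COc1ccc2c(c1)O[C@H](c1ccc(OCc3ccccc3)c(OCc3ccccc3)c1)[C@@H](OCc1ccccc1)[C@H]2c1cc(C(=O)CC(O)c3ccc(OCc4ccccc4)c(OCc4ccccc4)c3)c(OCOC)cc1OCc1ccccc1 | intermediate (not isolated)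
27 | (E)-1-[4-(benzyloxy)-2-(methoxymethoxy)-5-U-phenyl]-3-[3,4-bis(benzyloxy)phenyl]prop-2-en-1-one | c1ccccc1COc1ccc2c(c1)O[C@H](c1ccc(OCc3ccccc3)c(OCc3ccccc3)c1)[C@@H](OCc1ccccc1)[C@H]2c1cc(C(=O)/C=C/c3ccc(OCc4ccccc4)c(OCc4ccccc4)c3)c(OCOC)cc1OCc1ccccc1 | intermediate
28 | [4-(benzyloxy)-2-(methoxymethoxy)-5-U-phenyl]{(2R,3S)-3-[3,4-bis(benzyloxy)phenyl]oxiran-2-yl}methanone | c1ccccc1COc1ccc2c(c1)O[C@H](c1ccc(OCc3ccccc3)c(OCc3ccccc3)c1)[C@@H](OCc1ccccc1)[C@H]2c1cc(C(=O)[C@@H]3O[C@H]3c5ccc(OCc4ccccc4)c(OCc4ccccc4)c5)c(OCOC)cc1OCc1ccccc1 | intermediate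
29 | [4-(benzyloxy)-2-hydroxy-5-U-phenyl]{(2R,3S)-3-[3,4-bis(benzyloxy)phenyl]oxiran-2-yl}methanone | c1ccccc1COc1ccc2c(c1)O[C@H](c1ccc(OCc3ccccc3)c(OCc3ccccc3)c1)[C@@H](OCc1ccccc1)[C@H]2c1cc(C(=O)[C@@H]3O[C@H]3c5ccc(OCc4ccccc4)c(OCc4ccccc4)c5)c(O)cc1OCc1ccccc1 | intermediate (not isolated)
30 | (2R,3R)-7-(benzyloxy)-2-[3,4-bis(benzyloxy)phenyl]-3-hydroxy-6-U-chroman-4-one | c1ccccc1COc1ccc2c(c1)O[C@H](c1ccc(OCc3ccccc3)c(OCc3ccccc3)c1)[C@@H](OCc1ccccc1)[C@H]2c1cc3c(cc1OCc1ccccc1)O[C@H](c1ccc(OCc4ccccc4)c(OCc4ccccc4)c1)[C@@H](O)C3=O | intermediate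
31 | (2R,3S,4S)-7-(benzyloxy)-2-[3,4-bis(benzyloxy)phenyl]-6-U-chroman-3,4-diol | c1ccccc1COc1ccc2c(c1)O[C@H](c1ccc(OCc3ccccc3)c(OCc3ccccc3)c1)[C@@H](OCc1ccccc1)[C@H]2c1cc3c(cc1OCc1ccccc1)O[C@H](c1ccc(OCc4ccccc4)c(OCc4ccccc4)c1)[C@@H](O)[C@H]3O | intermediate
32 | (2R,3S,4S)-2-(3,4-dihydroxyphenyl)-6-[(2R,3S,4S)-2-(3,4-dihydroxyphenyl)-3,7-dihydroxychroman-4-yl]chroman-3,4,7-triol | Oc1ccc2c(c1)O[C@H](c1ccc(O)c(O)c1)[C@@H](O)[C@H]2c1cc2c(cc1O)O[C@H](c1ccc(O)c(O)c1)[C@@H](O)[C@H]2O | target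

**Step count and risks**

Total: 16 steps. Longest linear sequence: 13 steps (steps 2, 3, 6–16, from 4,6-dibromoresorcinol).

Steps most likely to fail:

1. Step 6. The enol silane may be protodesilylated faster than it adds, the highly stabilised cation may react outside the chiral ion pair (low enantioselectivity), or the endo/exo preference may be poor (3,4-cis/trans mixture). The fallback uses known reactions only; it sets out from 4 and aryllithium 10 and returns at 16.
   - Bromine–lithium exchange of 4 and quench with B(OiPr)3 give [2,4-bis(benzyloxy)-5-bromophenyl]boronic acid F1.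
   - Hayashi–Miyaura conjugate addition of F1 to commercial 7-(benzyloxy)coumarin (O=C1C=Cc2ccc(OCc3ccccc3)cc2O1) with Rh(acac)(C2H4)2 and the SEGPHOS enantiomer that delivers the aryl group to the required face (dioxane/H2O, 60 °C) sets C4 and gives (4R)-7-(benzyloxy)-4-[2,4-bis(benzyloxy)-5-bromophenyl]chroman-2-one F2.
   - LiN(SiMe3)2 and 2-(phenylsulfonyl)-3-phenyloxaziridine hydroxylate the lactone enolate anti to the C4 aryl group to give trans-3-hydroxy lactone F3.
   - Benzyl 2,2,2-trichloroacetimidate with catalytic TfOH gives the trans-3-benzyloxy lactone F4.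
   - Deprotonation (LiN(SiMe3)2, −78 °C) and kinetic protonation anti to the aryl group with 2,6-di-tert-butylphenol give the cis-3-benzyloxy lactone F5.
   - One equivalent of aryllithium 10 at −78 °C opens the lactone to the ketone and hence to hemiketal 16.

2. Step 8. Facial selectivity in the capture of the benzylic cation may be insufficient, or reversible re-ionisation of the product may erode it. The fallback replaces the SN1 closure by a stereospecific SN2 closure; it sets out from 16 and returns at 19.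
   - Non-chelating Felkin–Anh reduction of 16 (through 17) with KBH(s-Bu)3 in THF at −78 °C gives the 1,2-syn alcohol (1S,2S,3R)-2-(benzyloxy)-1-[3,4-bis(benzyloxy)phenyl]-3-[4-(benzyloxy)-2-hydroxyphenyl]-3-[2,4-bis(benzyloxy)-5-bromophenyl]propan-1-ol F6, separated from any anti epimer.
   - Mitsunobu cycloetherification (PPh3, diisopropyl azodicarboxylate, THF, 0 °C) lets the phenol displace the activated carbinol with inversion to give 19.

3. Step 14. Under acid the protonated epoxide may suffer a 1,2-aroyl shift or chloride opening, and the upper flavan may ionise at C2. The fallback closes ring F without acid; it sets out from 22 and returns at 30.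
   - Allylation of 22 (allyl bromide, K2CO3, DMF) gives 1-[2-(allyloxy)-4-(benzyloxy)-5-U-phenyl]ethan-1-one F7.
   - Claisen–Schmidt condensation with 25 gives the (E)-chalcone F8.
   - Juliá–Colonna epoxidation (poly-L-leucine, urea–H2O2, DBU) gives the (2R,3S)-epoxide F9.
   - Pd(PPh3)4 (zerovalent palladium) with K2CO3 in MeOH removes the allyl group, and the phenoxide closes ring F in the same flask by base-mediated 6-endo epoxide opening (the cyclisation half of the Algar–Flynn–Oyamada reaction) to give 30.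

Further compounds

F1 | step 6 | [2,4-bis(benzyloxy)-5-bromophenyl]boronic acid | OB(O)c1cc(Br)c(OCc2ccccc2)cc1OCc1ccccc1
F2 | step 6 | (4R)-7-(benzyloxy)-4-[2,4-bis(benzyloxy)-5-bromophenyl]chroman-2-one | c1ccccc1COc1ccc2c(c1)OC(=O)C[C@H]2c1cc(Br)c(OCc3ccccc3)cc1OCc1ccccc1
F3 | step 6 | (3R,4R)-7-(benzyloxy)-4-[2,4-bis(benzyloxy)-5-bromophenyl]-3-hydroxychroman-2-one (3,4-trans) | c1ccccc1COc1ccc2c(c1)OC(=O)[C@H](O)[C@H]2c1cc(Br)c(OCc3ccccc3)cc1OCc1ccccc1
F4 | step 6 | (3R,4R)-3,7-bis(benzyloxy)-4-[2,4-bis(benzyloxy)-5-bromophenyl]chroman-2-one (3,4-trans) | c1ccccc1COc1ccc2c(c1)OC(=O)[C@H](OCc1ccccc1)[C@H]2c1cc(Br)c(OCc3ccccc3)cc1OCc1ccccc1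
F5 | step 6 | (3S,4R)-3,7-bis(benzyloxy)-4-[2,4-bis(benzyloxy)-5-bromophenyl]chroman-2-one (3,4-cis) | c1ccccc1COc1ccc2c(c1)OC(=O)[C@@H](OCc1ccccc1)[C@H]2c1cc(Br)c(OCc3ccccc3)cc1OCc1ccccc1
F6 | step 8 | (1S,2S,3R)-2-(benzyloxy)-1-[3,4-bis(benzyloxy)phenyl]-3-[4-(benzyloxy)-2-hydroxyphenyl]-3-[2,4-bis(benzyloxy)-5-bromophenyl]propan-1-ol | O[C@@H](c1ccc(OCc2ccccc2)c(OCc2ccccc2)c1)[C@@H](OCc1ccccc1)[C@H](c1ccc(OCc2ccccc2)cc1O)c1cc(Br)c(OCc2ccccc2)cc1OCc1ccccc1
F7 | step 14 | 1-[2-(allyloxy)-4-(benzyloxy)-5-U-phenyl]ethan-1-one | c1ccccc1COc1ccc2c(c1)O[C@H](c1ccc(OCc3ccccc3)c(OCc3ccccc3)c1)[C@@H](OCc1ccccc1)[C@H]2c1cc(C(C)=O)c(OCC=C)cc1OCc1ccccc1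
F8 | step 14 | (E)-1-[2-(allyloxy)-4-(benzyloxy)-5-U-phenyl]-3-[3,4-bis(benzyloxy)phenyl]prop-2-en-1-one | c1ccccc1COc1ccc2c(c1)O[C@H](c1ccc(OCc3ccccc3)c(OCc3ccccc3)c1)[C@@H](OCc1ccccc1)[C@H]2c1cc(C(=O)/C=C/c3ccc(OCc4ccccc4)c(OCc4ccccc4)c3)c(OCC=C)cc1OCc1ccccc1
F9 | step 14 | [2-(allyloxy)-4-(benzyloxy)-5-U-phenyl]{(2R,3S)-3-[3,4-bis(benzyloxy)phenyl]oxiran-2-yl}methanone | c1ccccc1COc1ccc2c(c1)O[C@H](c1ccc(OCc3ccccc3)c(OCc3ccccc3)c1)[C@@H](OCc1ccccc1)[C@H]2c1cc(C(=O)[C@@H]3O[C@H]3c5ccc(OCc4ccccc4)c(OCc4ccccc4)c5)c(OCC=C)cc1OCc1ccccc1
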